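Time has stopped adding much product in the alpha run, the very flask that is asked about. From 20.0 h to 50.0 h its product reads 18.4 % and then 18.9 %, against a scatter of 0.3 percentage points per reading, so the question is what a dose of free catalyst buys.

common to all: solid substrate 0.10 M; temperature −20 °C

| flask | reagent | free catalyst | remark | time |
|---|---|---|---|---|
| alpha | 0.12 M | 2 mM | the very flask that is asked about, followed so far |  |
| flask | 0.120 M | 2.0 mM |  | 2.0 d |

alpha run (percent of the solid substrate charged)

| time / h | product / % | solid substrate / % |
|---|---|---|
| 4.00 | 9.5 | 78.8 |
| 12.0 | 17.9 | 56.6 |
| 20.0 | 18.4 | 49.6 |
| 30.0 | 18.8 | 47.7 |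
| 50.0 | 18.9 | 47.1 |

(readings scatter by 0.3 percentage points)

- blue: at 2.0 d add free catalyst, 50.0 % of the amount charged, then wait 25 h
- red: at 2.0 d raise the temperature by 10 K, then wait 25 h
- green: change nothing and wait 25 h more
- teal: at 2.0 d take out 90 % of the product then present, then wait 25 h
- amber: at 2.0 d add reagent, 100 % of the amount charged, then wait 25 h

- solid substrate is a solid; its amount is given per volume of the solution
- what is taken out of product is counted as made
- reactions considered so far: starting material + reagent + free catalyst -> free catalyst + product; reagent + free catalyst -> spent catalyst; solid substrate <-> starting material
- at the start none of the solid substrate is in solution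
- additions bring no volume worth counting
- the earlier runs do not show what temperature does; that part of a forecast is a guess

1. product, in percent of the solid substrate first charged, at 2.0 d
2. what to do for the largest gain in product; "none" if nothing gains more than 2 percentage points (blue / red / green / teal / amber / none)
3. product present, with what was taken out counted in, in percent of the solid substrate first charged, after blue
4. product present, with what was taken out counted in, in percent of the solid substrate first charged, after teal

Dissolved starting material is whatever is neither product nor solid. That gives c(starting material) = 11.7 mM at 4.00 h, 25.5 mM at 12.0 h, 32.0 mM at 20.0 h and a plateau of 34.0 mM at 50.0 h. Product still to come shrinks from 9.4 points to 1 point between the first two of those times, although dissolved starting material rises. Correcting for that rise, I read the catalyst's decay as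

decay constant = 0.335 h⁻¹, mean life = 2.99 h

That mean life is far shorter than 2.0 d, so I expect about 18.9 % at 2.0 d, and no gain from green, red, teal or amber.

If both steps run as written, reagent and free catalyst cancel from the ratio of their rates. Product per catalyst lost then follows c(starting material). At its mean life the first charge saw about 8.74 mM, and it made 9.45 product per catalyst, so

reach = 1080 M⁻¹

This reach, product made per catalyst lost per unit of c(starting material), is a selectivity factor. Blue's dose of 1.00 mM multiplies it to 1.08.

Bound from above, solution held at plateau: gain 36.7 mM

Bound from below, no solid dissolving: gain 22.5 mM

Read from the alpha run, the solid makes up the deficit in solution at 0.181 h⁻¹. Over one mean life that supplies about 7.15 mM, so my working bracket, whose top is an estimate and not a strict bound, runs from 41.4 % to 48.5 %.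

The forecast says 18.9 % now, blue as best, 46 % after blue (38 % to 53 %) and 18.9 % after teal, on the ground that “Fresh catalyst works”. Its 46 % lies inside my bracket.

The flask gives 18.6 % now, blue as best, 47.0 % after blue and 18.6 % after teal.

    starting material + reagent + free catalyst → free catalyst + product (k = 0.970 M⁻² s⁻¹, Ea = 37.0 kJ mol⁻¹)
    reagent + free catalyst → spent catalyst (k = 8.70 × 10⁻⁴ M⁻¹ s⁻¹, Ea = 54.0 kJ mol⁻¹)
    solid substrate ⇌ starting material, rate k3*(cs3 - [starting material]) while solid is left; crystals form when [starting material] > cs3 (solubility = 34.0 mM, k = 5.40 × 10⁻⁵ s⁻¹)
    (constants at −20 °C)

In the flask blue gains 28 points and red 0 points, and 47.0 % falls inside the bracket. At 24.0 h the flask's free catalyst already stood at 0.0418 % of its charge. Divided by the reach, blue's gain means its dose worked at a mean c(starting material) of 26.3 mM. The neighbour flask charged with 0.0080 M free catalyst gives 45.3 % at 2.0 d, which by the same reach means a mean c(starting material) of 5.24 mM.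

The data were computed for substances that don't exist, noise included.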